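**Assumption:** resorcinol, (E)-geranyl bromide, isovanillin, the Weinreb-amide phosphonate and the named catalysts/ligands are taken as commercial. The THP acetal centre in 7 and 12 is racemic and irrelevant, because it is removed in step 9.

## Retrosynthetic overview

1. Target ⇐ tris-MOM dihydroflavonol by global MOM removal (last step).
2. The pyranone C-ring is the only ring formed, and it is formed last: O1–C2 and C3–OH come from a 2'-hydroxychalcone by a new hydroxy-anchored asymmetric epoxidation/6-endo cyclisation. The A and B rings are bought as arenes.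
3. Chalcone ⇐ C4–C4a disconnection: aryllithium of the A-ring THP ether plus a B-ring cinnamoyl Weinreb amide made from isovanillin.
4. A-ring ⇐ a C2-symmetric 4-geranyl-3,5-bis(MOMO)phenol. The geranyl group is para to the oxygen that becomes O1, so both ortho sites are equivalent and 6-geranyl (not 8-geranyl) regiochemistry is fixed by symmetry.
5. That phenol ⇐ resorcinol by directed metalation/geranylation, then Ir C–H borylation/oxidation.

## Route

**Step 1**
Reactants: 1 resorcinol
Product: 2 1,3-bis(methoxymethoxy)benzene
Conditions: NaH, MOMCl, DMF, 0 °C → rt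
Reagents that add atoms: chloromethyl methyl ether, COCCl
Why: Williamson-type O-alkylation of both phenoxides installs MOM groups that serve as protecting groups and as directed-metalation groups.

**Step 2**
Reactants: 2 1,3-bis(methoxymethoxy)benzene; 3 geranyl bromide [(2E)-1-bromo-3,7-dimethylocta-2,6-diene]
Product: 4 2-[(2E)-3,7-dimethylocta-2,6-dien-1-yl]-1,3-bis(methoxymethoxy)benzene
Conditions: n-BuLi, THF, 0 °C → rt; CuI (10 mol %), then 3, −40 °C → rt
Reagents that add atoms: none beyond the listed reactants
Why: Directed ortho-metalation at C2 (flanked by two OMOM groups) followed by copper-assisted SN2 allylation gives the linear geranyl arene with the E-alkene retained.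

**Step 3**
Reactants: 4
Product: 5 2-{4-[(2E)-3,7-dimethylocta-2,6-dien-1-yl]-3,5-bis(methoxymethoxy)phenyl}-4,4,5,5-tetramethyl-1,3,2-dioxaborolane
Conditions: B2pin2, [Ir(OMe)(cod)]2 (1.5 mol %), dtbpy (3 mol %), cyclohexane, 70 °C
Reagents that add atoms: bis(pinacolato)diboron, CC1(C)OB(OC1(C)C)B1OC(C)(C)C(C)(C)O1
Why: Sterically controlled Ir-catalysed aromatic C–H borylation occurs at the only C–H with no ortho substituent, which is para to the geranyl group.

**Step 4**
Reactants: 5
Product: 6 4-[(2E)-3,7-dimethylocta-2,6-dien-1-yl]-3,5-bis(methoxymethoxy)phenol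
Conditions: 30% H2O2, NaOH, THF/H2O, 0 °C
Reagents that add atoms: hydrogen peroxide, OO
Why: Ipso-oxidation of the aryl boronate (1,2-aryl shift from B to O) gives the phenol, and alkaline peroxide does not touch the isolated trisubstituted alkenes.

**Step 5**
Reactants: 6
Product: 7 2-{4-[(2E)-3,7-dimethylocta-2,6-dien-1-yl]-3,5-bis(methoxymethoxy)phenoxy}tetrahydro-2H-pyran (racemic acetal)
Conditions: DHP, PPTS (cat.), CH2Cl2, rt
Reagents that add atoms: 3,4-dihydro-2H-pyran, C1=COCCC1
Why: Acid-catalysed acetalisation marks the future O1 oxygen with a group that directs metalation and is cleaved by much milder acid than the aryl MOM ethers.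

**Step 6**
Reactants: 8 isovanillin (3-hydroxy-4-methoxybenzaldehyde)
Product: 9 4-methoxy-3-(methoxymethoxy)benzaldehyde
Conditions: MOMCl, i-Pr2NEt, CH2Cl2, 0 °C → rt
Reagents that add atoms: chloromethyl methyl ether, COCCl
Why: Standard MOM protection of the phenol, with the 3'-OH/4'-OMe pattern already differentiated in the starting material.

**Step 7**
Reactants: 9; 10 diethyl {2-[methoxy(methyl)amino]-2-oxoethyl}phosphonate
Product: 11 (2E)-N-methoxy-3-[4-methoxy-3-(methoxymethoxy)phenyl]-N-methylprop-2-enamide
Conditions: NaH, THF, 0 °C → rt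
Reagents that add atoms: none beyond the listed reactants
Why: Horner–Wadsworth–Emmons olefination with a stabilised phosphonate gives the E-cinnamoyl Weinreb amide.

**Step 8**
Reactants: 7; 11
Product: 12 (2E)-1-{3-[(2E)-3,7-dimethylocta-2,6-dien-1-yl]-2,4-bis(methoxymethoxy)-6-(tetrahydro-2H-pyran-2-yloxy)phenyl}-3-[4-methoxy-3-(methoxymethoxy)phenyl]prop-2-en-1-one
Conditions: n-BuLi, TMEDA, THF, −20 → 0 °C; then 11, −78 → 0 °C; aq NH4Cl
Reagents that add atoms: none beyond the listed reactants
Why: Directed ortho-metalation at either of the two symmetry-equivalent sites flanked by OTHP and OMOM, then Weinreb ketone synthesis (1,2-addition via the chelated tetrahedral intermediate), gives the E-chalcone with the ketone ortho to the future O1.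

**Step 9**
Reactants: 12
Product: 13 (2E)-1-{3-[(2E)-3,7-dimethylocta-2,6-dien-1-yl]-6-hydroxy-2,4-bis(methoxymethoxy)phenyl}-3-[4-methoxy-3-(methoxymethoxy)phenyl]prop-2-en-1-one
Conditions: PPTS (0.2 equiv), MeOH, rt
Reagents that add atoms: none
Why: Selective acid methanolysis of the aryl THP acetal in the presence of the less labile aryl MOM ethers frees only the phenol flanked by H and C=O, so only this oxygen can later close the ring.

**Step 10 (new step)**
Reactants: 13
Product: 14 (2R,3R)-6-[(2E)-3,7-dimethylocta-2,6-dien-1-yl]-3-hydroxy-2-[4-methoxy-3-(methoxymethoxy)phenyl]-5,7-bis(methoxymethoxy)-2,3-dihydro-4H-chromen-4-one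
Conditions: La(O-i-Pr)3/(S)-BINOL/Ph3As=O (1:1:1, 25 mol %), TBHP (1.5 equiv, decane), 4 Å MS, THF, 0 °C → rt; then CSA (to ca. pH 3), same pot, 0 °C
Reagents that add atoms: tert-butyl hydroperoxide, CC(C)(C)OO
Why: Proposed new method: a hydroxy-anchored asymmetric "interrupted Algar–Flynn–Oyamada" reaction, in which the 2'-phenoxide and C=O chelate the chiral La–BINOLate–arsine oxide centre (planar s-cis enone), La–OOt-Bu adds to one face of Cβ and the enolate closes to the (αR,βS)-trans-epoxide (nucleophilic, so the geranyl alkenes are inert), and Lewis/Brønsted-acid activation of the benzylic, alkoxyaryl-stabilised Cβ–O bond then lets the neighbouring phenol open it 6-endo with inversion (not the 5-exo aurone mode of alkaline AFO conditions), setting C3 = R by retention and C2 = R by inversion (2,3-trans); the closest known reactions are lanthanide–BINOL/TBHP Weitz–Scheffer epoxidation of O-protected chalcones and acid-mediated cyclisation of 2'-hydroxychalcone epoxides to trans-dihydroflavonols.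

**Step 11**
Reactants: 14
Product: 15 4'-O-methyldiplacol [(2R,3R)-6-[(2E)-3,7-dimethylocta-2,6-dien-1-yl]-3,5,7-trihydroxy-2-(3-hydroxy-4-methoxyphenyl)-2,3-dihydro-4H-chromen-4-one]
Conditions: 3 M aq HCl/MeOH (1:5), 40 °C, 1–2 h (monitored)
Reagents that add atoms: none
Why: Acid-catalysed acetal methanolysis removes the three MOM ethers; the trans-dihydroflavonol is the thermodynamic isomer, and with a 4'-OMe group there is no quinone-methide pathway to epimerise C2.

## Compound list

1 | resorcinol | Oc1cccc(O)c1 | starting material
2 | 1,3-bis(methoxymethoxy)benzene | COCOc1cccc(OCOC)c1 | intermediate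
3 | geranyl bromide | BrC/C=C(\C)CCC=C(C)C | starting material
4 | 2-geranyl-1,3-bis(methoxymethoxy)benzene | COCOc1cccc(OCOC)c1C/C=C(\C)CCC=C(C)C | intermediate
5 | 4-geranyl-3,5-bis(methoxymethoxy)phenylboronic acid pinacol ester | COCOc1cc(B2OC(C)(C)C(C)(C)O2)cc(OCOC)c1C/C=C(\C)CCC=C(C)C | intermediate
6 | 4-geranyl-3,5-bis(methoxymethoxy)phenol | COCOc1cc(O)cc(OCOC)c1C/C=C(\C)CCC=C(C)C | intermediate
7 | THP ether of 6 (racemic acetal) | COCOc1cc(OC2CCCCO2)cc(OCOC)c1C/C=C(\C)CCC=C(C)C | intermediate
8 | isovanillin | COc1ccc(C=O)cc1O | starting material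
9 | 4-methoxy-3-(methoxymethoxy)benzaldehyde | COCOc1cc(C=O)ccc1OC | intermediate
10 | diethyl {2-[methoxy(methyl)amino]-2-oxoethyl}phosphonate | CCOP(=O)(CC(=O)N(C)OC)OCC | starting material
11 | (E)-N-methoxy-3-[4-methoxy-3-(methoxymethoxy)phenyl]-N-methylacrylamide | COCOc1cc(/C=C/C(=O)N(C)OC)ccc1OC | intermediate
12 | (E)-2'-OTHP-4',6'-bis(OMOM)-5'-geranyl chalcone with 3-OMOM-4-OMe B-ring | COCOc1cc(OC2CCCCO2)c(C(=O)/C=C/c2ccc(OC)c(OCOC)c2)c(OCOC)c1C/C=C(\C)CCC=C(C)C | intermediate
13 | (E)-2'-hydroxy-4',6'-bis(OMOM)-5'-geranyl chalcone with 3-OMOM-4-OMe B-ring | COCOc1cc(O)c(C(=O)/C=C/c2ccc(OC)c(OCOC)c2)c(OCOC)c1C/C=C(\C)CCC=C(C)C | intermediate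
14 | (2R,3R)-6-geranyl-3-hydroxy-5,7-bis(OMOM)-2-[4-methoxy-3-(OMOM)phenyl]chroman-4-one | COc1ccc([C@H]2Oc3cc(OCOC)c(C/C=C(\C)CCC=C(C)C)c(OCOC)c3C(=O)[C@@H]2O)cc1OCOC | intermediate
15 | 4'-O-methyldiplacol | COc1ccc([C@H]2Oc3cc(O)c(C/C=C(\C)CCC=C(C)C)c(O)c3C(=O)[C@@H]2O)cc1O | target

## Summary

Total step count: 11
Longest linear sequence: 9 steps (steps 1–5 and 8–11, from resorcinol)

Three steps most likely to fail, with fallbacks:

1. **Step 10 (proposed new reaction).** Risks are catalyst sequestration by the free phenol, competing racemic oxa-Michael closure to the flavanone, 5-exo (aurone) closure, a minor cis diastereomer from SN1 leakage at C2, or the opposite facial sense (then use (R)-BINOL). Fallback with known chemistry: keep the phenol masked and epoxidise THP-chalcone 12 by Julia–Colonna epoxidation (poly-L-leucine, urea·H2O2, DBU) to the (αR,βS)-epoxide. Then treat with PPTS/MeOH, which removes the THP group and drives the established acid-mediated 6-endo epoxide opening to 14. If the ee is low on this hindered ketone, make the B-ring (2R,3S)-epoxy Weinreb amide or acylpyrrole separately by established asymmetric epoxidation and add the aryllithium from 7 to it.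

2. **Step 11 (acidic MOM removal next to a geranyl chain).** Risks are acid-induced cyclisation of the 5- or 7-OH onto the geranyl alkene (chroman formation) or Markovnikov addition of MeOH. Fallback: change the protecting-group plan by using SEMCl instead of MOMCl in steps 1 and 6. SEM is an equally good metalation director and survives step 9, so the end game becomes MgBr2·OEt2 or fluoride deprotection instead of protic acid.

3. **Step 3 (Ir borylation in the presence of the geranyl alkenes).** Risks are alkene hydroboration or isomerisation, or slow borylation of the electron-rich arene. Fallback: invert the order. Borylate and oxidise 2 (no alkene present) to 3,5-bis(methoxymethoxy)phenol, protect it as the TIPS ether (non-directing, blocks its ortho sites), geranylate by lithiation at the only site between two OMOM groups, then remove TIPS with TBAF to reach 6.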